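**Plan**

- The target is achiral. Ring A is the 2-butyryl-6,6-dimethyl triketone enol, ring B the central butyrylphloroglucinol, and ring C the aryl methyl ether (C1 bridge carbon, C2 OH, C3 CH3, C4 OCH3, C5 butyryl, C6 OH).
- Retrosynthetic cuts, in order: the two C–C bonds of the ring A–CH2–ring B bridge; the two aryl–CO bonds of the butyryl groups on rings B and C; then, within ring C, C2–C3, C4–C5 and C1–C2.
- Enabling feature: in ring C the contiguous C2–OH, C3–CH3, C4–OCH3 triad, flanked by C5–H, C6–O and the C1–CH2–ring B link, is what a ketene carbonyl, 1-methoxypropyne and a 3-benzyloxy-4-(arylmethyl)cyclobutenone assemble.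
- Forward: ring B is bought as 1,3,5-tris(benzyloxy)benzene, formylated and extended to a propanoic acid that already holds the B–C methylene. A ketene/benzyloxyacetylene [2+2] gives the cyclobutenone, and ring C then arises by benzannulation. Debenzylation and double butyrylation follow, and ring A (from phloroglucinol by acylation and geminal dimethylation) is attached last through one carbon from an iminium salt.
- Stereochemistry: none in the target. The only stereocenter on the way (C4 of the cyclobutenone, racemic) is erased when ring C aromatizes.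

Key step: step 7

Remark: the target is taken exactly as its SMILES draws it (ring C butyryl between OCH3 and OH, bridge carbon between two OH groups, ring A in the drawn enol tautomer); 1,3,5-tris(benzyloxy)benzene is assumed to be purchasable; conjugate bases formed by simple deprotonation are not numbered separately.

**Route**

Step 1
Reactants: 1 1,3,5-tris(benzyloxy)benzene
Product: 3 2,4,6-tris(benzyloxy)benzaldehyde, via iminium chloride 2 (not isolated)
Conditions: POCl3 (1.2 equiv), DMF, 0 → 60 °C; then ice–water, rt
Reagents that add atoms: N,N-dimethylformamide, CN(C)C=O; water, O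
Why: Vilsmeier–Haack formylation of the strongly activated triether, whose three free ring positions are equivalent, should stop after one substitution because the iminium group deactivates the ring, and the benzyl ethers are stable to POCl3/DMF and to the aqueous hydrolysis of the iminium salt.

Step 2
Reactants: 3 2,4,6-tris(benzyloxy)benzaldehyde; 4 Meldrum's acid
Product: 7 3-[2,4,6-tris(benzyloxy)phenyl]propanoic acid, via arylidene Meldrum's acid 5 (not isolated), via benzyl Meldrum's acid 6 (not isolated)
Conditions: HCO2H–Et3N (5:2), 95–100 °C; then aq HCl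
Reagents that add atoms: none
Why: One-pot Knoevenagel condensation, conjugate hydride transfer from triethylammonium formate to the alkylidene Meldrum's acid, and hydrolytic decarboxylation should give the arylpropanoic acid without hydrogen gas, so the benzyl ethers stay in place.

Step 3
Reactants: 8 benzyl alcohol; 9 trichloroethylene
Product: 11 benzyl (E)-1,2-dichlorovinyl ether, via dichloroacetylene 10 (not isolated)
Conditions: KH, THF, 0 °C; then 9, −50 °C → rt
Reagents that add atoms: none
Why: Alkoxide-induced dehydrochlorination of trichloroethylene followed by anti addition of benzyloxide to the chloroalkyne is the standard elimination–addition route to 1,2-dichlorovinyl ethers; the anti addition sets the E geometry, which is of no later consequence.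

Step 4
Reactants: 11 benzyl (E)-1,2-dichlorovinyl ether
Product: 14 benzyl ethynyl ether, via benzyl chloroethynyl ether 12 (not isolated), via lithium benzyloxyethynide 13 (not isolated)
Conditions: n-BuLi (2.2 equiv), Et2O, −78 °C; then MeOH, −78 → 0 °C; kept as a cold ethereal solution
Reagents that add atoms: none
Why: Dehydrochlorination and then chlorine–lithium exchange with n-BuLi is the usual conversion of dichlorovinyl ethers into lithium alkoxyacetylides; cold protonation should give the terminal ynol ether well below the temperature at which benzyl alkynyl ethers rearrange.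

Step 5
Reactants: 7 3-[2,4,6-tris(benzyloxy)phenyl]propanoic acid; 14 benzyl ethynyl ether
Product: 17 3-(benzyloxy)-4-[[2,4,6-tris(benzyloxy)phenyl]methyl]cyclobut-2-en-1-one (racemic), via acid chloride 15 (not isolated), via monoalkylketene 16 (not isolated)
Conditions: Me2C=C(Cl)NMe2, CH2Cl2, 0 °C → rt; then 14 (2.5 equiv), Et3N (slow addition), 0 °C → rt
Reagents that add atoms: none
Why: Neutral acid chloride formation with the α-chloroenamine avoids Vilsmeier-type attack on the electron-rich ring, and amine dehydrochlorination to the ketene with in situ [2+2] cycloaddition to an alkoxyacetylene (ketene carbonyl carbon to the unsubstituted alkyne carbon) is the established route to 4-substituted 3-alkoxycyclobutenones; the new C4 stereocenter forms racemic and is destroyed in step 7.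

Step 6
Reactants: 18 2-chloro-1,1-dimethoxyethane
Product: 20 1-methoxyprop-1-yne, via sodium methoxyethynide 19 (not isolated)
Conditions: NaNH2 (3.2 equiv), liq. NH3, −33 °C; then MeI, −33 °C → rt; distillation
Reagents that add atoms: iodomethane, CI
Why: Double elimination and deprotonation of the chloroacetal by sodium amide, followed by C-alkylation of the alkoxyacetylide in liquid ammonia, is the textbook preparation of 1-alkoxyalk-1-ynes.

Step 7
Reactants: 17 3-(benzyloxy)-4-[[2,4,6-tris(benzyloxy)phenyl]methyl]cyclobut-2-en-1-one; 20 1-methoxyprop-1-yne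
Product: 25 5-(benzyloxy)-3-methoxy-2-methyl-6-[[2,4,6-tris(benzyloxy)phenyl]methyl]phenol, via vinylketene 21 (not isolated), via vinylcyclobutenone 22 (not isolated), via dienylketene 23 (not isolated), via cyclohexadienone 24 (not isolated)
Conditions: 20 (3 equiv), toluene, 110 °C then 145 °C, sealed tube
Reagents that add atoms: none
Why: Thermal 4π electrocyclic opening of 17 gives vinylketene 21, whose ketene C=C adds to the ynol ether in a regiospecific [2+2] cycloaddition (ketene carbonyl carbon to the methyl-bearing alkyne carbon, forming ring C bonds C2–C3 and C4–C5) to give vinylcyclobutenone 22; a second 4π opening gives dienylketene 23, 6π electrocyclization closes C1–C2 to cyclohexadienone 24, and tautomerization should deliver the phenol. The closest known reaction type is the Danheiser benzannulation of cyclobutenones with alkoxy- and siloxyalkynes, which gives resorcinol monoethers; here the 3-benzyloxy group of 17 turns the product into a phloroglucinol with three differently masked oxygens (C2–OH, C4–OCH3, C6–OBn). Ring C, the only ring formed, closes by a thermally allowed disrotatory 6π electrocyclization of the (3E)-dienylketene. No stereocenter is created, and the racemic C4 of 17 becomes the aromatic C1. The selectivity needed is the orientation of the ketene–alkyne [2+2], which the oxygen-polarized triple bond of 20 secures so that CH3 ends ortho and OCH3 meta to the new hydroxyl; 20 has no β-hydrogen in its O-alkyl group and so cannot fragment by a retro-ene path at the temperature needed to open the donor-substituted cyclobutenone.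

Step 8
Reactants: 25 5-(benzyloxy)-3-methoxy-2-methyl-6-[[2,4,6-tris(benzyloxy)phenyl]methyl]phenol
Product: 26 2-[(2,6-dihydroxy-4-methoxy-3-methylphenyl)methyl]benzene-1,3,5-triol
Conditions: H2 (1 atm), Pd/C, EtOAc–MeOH, rt; filtered under argon and used at once
Reagents that add atoms: none
Why: Catalytic hydrogenolysis should cleave the four aryl benzyl ethers, while the diarylmethane CH2, the methyl ether and the arenes are inert under these conditions.

Step 9
Reactants: 26 2-[(2,6-dihydroxy-4-methoxy-3-methylphenyl)methyl]benzene-1,3,5-triol; 27 butanoyl chloride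
Product: 28 1-[3-[(3-butanoyl-2,6-dihydroxy-4-methoxy-5-methylphenyl)methyl]-2,4,6-trihydroxyphenyl]butan-1-one
Conditions: 27 (2.2 equiv), AlCl3 (6 equiv), CH2Cl2–PhNO2, 0 °C → rt; then ice, 2 M HCl
Reagents that add atoms: none
Why: Friedel–Crafts C-acylation of a polyphenol, in which ring C has only C5 free and ring B has two equivalent free positions, each ring being deactivated by its first acyl group, so two equivalents should stop at one butyryl per ring; the C4 methyl ether should survive because the new carbonyl chelates the C6 phenoxide instead.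

Step 10
Reactants: 29 phloroglucinol; 27 butanoyl chloride
Product: 30 1-(2,4,6-trihydroxyphenyl)butan-1-one
Conditions: 27 (1.05 equiv), AlCl3 (4 equiv), CH2Cl2–PhNO2, 0 → 40 °C; then ice, 2 M HCl
Reagents that add atoms: none
Why: Friedel–Crafts mono-acylation of phloroglucinol is the standard entry to acylphloroglucinols, the first acyl group slowing a second acylation.

Step 11
Reactants: 30 1-(2,4,6-trihydroxyphenyl)butan-1-one
Product: 31 2-butanoyl-3,5-dihydroxy-6,6-dimethylcyclohexa-2,4-dien-1-one (butyrylfilicinic acid)
Conditions: NaOMe (3 equiv), MeI (2.2 equiv), MeOH, 0 °C → rt; then aq HCl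
Reagents that add atoms: iodomethane, CI
Why: Dearomatizing geminal C-methylation of an acylphloroglucinol (the first methyl makes that ring carbon the most nucleophilic enolate position) is the classical preparation of acylfilicinic acids.

Step 12
Reactants: 31 butyrylfilicinic acid; 28 1-[3-[(3-butanoyl-2,6-dihydroxy-4-methoxy-5-methylphenyl)methyl]-2,4,6-trihydroxyphenyl]butan-1-one
Product: 34 Filixsaure as drawn (2-butanoyl-4-[[3-butanoyl-5-[(3-butanoyl-2,6-dihydroxy-4-methoxy-5-methylphenyl)methyl]-2,4,6-trihydroxyphenyl]methyl]-3,5-dihydroxy-6,6-dimethylcyclohexa-2,4-dien-1-one), via Mannich base 32 (not isolated), via methylidene triketone 33 (not isolated)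
Conditions: [Me2N=CH2]I (1 equiv per 31), MeCN, 0 °C → rt; then 28 (0.9 equiv), 50 °C
Reagents that add atoms: N,N-dimethylmethylideneammonium iodide, C=[N+](C)C.[I-]
Why: Mannich aminomethylation at the only free ring carbon of 31, then thermal elimination of dimethylamine to the methylidene triketone and Friedel–Crafts-type conjugate addition of the single free position of ring B, is the quinone-methide route to unsymmetrical methylene-bridged acylphloroglucinols; placing the electrophile on ring A before 28 is added should favour cross- over homo-coupling.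

**Compound list**

1 | 1,3,5-tris(benzyloxy)benzene | c1ccc(COc2cc(OCc3ccccc3)cc(OCc3ccccc3)c2)cc1 | starting material
2 | N-methyl-N-[[2,4,6-tris(benzyloxy)phenyl]methylidene]methanaminium chloride | C[N+](C)=Cc1c(OCc2ccccc2)cc(OCc2ccccc2)cc1OCc1ccccc1.[Cl-] | intermediate (not isolated)
3 | 2,4,6-tris(benzyloxy)benzaldehyde | O=Cc1c(OCc2ccccc2)cc(OCc2ccccc2)cc1OCc1ccccc1 | intermediate
4 | Meldrum's acid (2,2-dimethyl-1,3-dioxane-4,6-dione) | CC1(C)OC(=O)CC(=O)O1 | starting material
5 | 2,2-dimethyl-5-[[2,4,6-tris(benzyloxy)phenyl]methylidene]-1,3-dioxane-4,6-dione | CC1(C)OC(=O)C(=Cc2c(OCc3ccccc3)cc(OCc3ccccc3)cc2OCc2ccccc2)C(=O)O1 | intermediate (not isolated)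
6 | 2,2-dimethyl-5-[[2,4,6-tris(benzyloxy)phenyl]methyl]-1,3-dioxane-4,6-dione | CC1(C)OC(=O)C(Cc2c(OCc3ccccc3)cc(OCc3ccccc3)cc2OCc2ccccc2)C(=O)O1 | intermediate (not isolated)
7 | 3-[2,4,6-tris(benzyloxy)phenyl]propanoic acid | OC(=O)CCc1c(OCc2ccccc2)cc(OCc2ccccc2)cc1OCc1ccccc1 | intermediate
8 | benzyl alcohol | OCc1ccccc1 | starting material
9 | trichloroethylene | ClC=C(Cl)Cl | starting material
10 | dichloroacetylene | ClC#CCl | intermediate (not isolated)
11 | benzyl (E)-1,2-dichlorovinyl ether | Cl/C=C(/Cl)OCc1ccccc1 | intermediate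
12 | benzyl chloroethynyl ether | ClC#COCc1ccccc1 | intermediate (not isolated)
13 | lithium (benzyloxy)ethynide | [Li]C#COCc1ccccc1 | intermediate (not isolated)
14 | benzyl ethynyl ether (benzyloxyacetylene) | C#COCc1ccccc1 | intermediate
15 | 3-[2,4,6-tris(benzyloxy)phenyl]propanoyl chloride | ClC(=O)CCc1c(OCc2ccccc2)cc(OCc2ccccc2)cc1OCc1ccccc1 | intermediate (not isolated)
16 | 3-[2,4,6-tris(benzyloxy)phenyl]prop-1-en-1-one (monoalkylketene) | O=C=CCc1c(OCc2ccccc2)cc(OCc2ccccc2)cc1OCc1ccccc1 | intermediate (not isolated)
17 | 3-(benzyloxy)-4-[[2,4,6-tris(benzyloxy)phenyl]methyl]cyclobut-2-en-1-one (racemic) | O=C1C=C(OCc2ccccc2)C1Cc1c(OCc2ccccc2)cc(OCc2ccccc2)cc1OCc1ccccc1 | intermediate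
18 | 2-chloro-1,1-dimethoxyethane | COC(CCl)OC | starting material
19 | sodium methoxyethynide | [Na]C#COC | intermediate (not isolated)
20 | 1-methoxyprop-1-yne | CC#COC | intermediate
21 | (3Z)-3-(benzyloxy)-5-[2,4,6-tris(benzyloxy)phenyl]penta-1,3-dien-1-one | O=C=C/C(OCc1ccccc1)=C/Cc1c(OCc2ccccc2)cc(OCc2ccccc2)cc1OCc1ccccc1 | intermediate (not isolated)
22 | 4-[(1Z)-1-(benzyloxy)-3-[2,4,6-tris(benzyloxy)phenyl]prop-1-en-1-yl]-3-methoxy-2-methylcyclobut-2-en-1-one (racemic) | O=C1C(C)=C(OC)C1/C(OCc1ccccc1)=C/Cc1c(OCc2ccccc2)cc(OCc2ccccc2)cc1OCc1ccccc1 | intermediate (not isolated)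
23 | (3E,5Z)-5-(benzyloxy)-3-methoxy-2-methyl-7-[2,4,6-tris(benzyloxy)phenyl]hepta-1,3,5-trien-1-one | O=C=C(C)/C(OC)=C\C(OCc1ccccc1)=C\Cc1c(OCc2ccccc2)cc(OCc2ccccc2)cc1OCc1ccccc1 | intermediate (not isolated)
24 | 5-(benzyloxy)-3-methoxy-2-methyl-6-[[2,4,6-tris(benzyloxy)phenyl]methyl]cyclohexa-2,4-dien-1-one (racemic) | O=C1C(C)=C(OC)C=C(OCc2ccccc2)C1Cc1c(OCc2ccccc2)cc(OCc2ccccc2)cc1OCc1ccccc1 | intermediate (not isolated)
25 | 5-(benzyloxy)-3-methoxy-2-methyl-6-[[2,4,6-tris(benzyloxy)phenyl]methyl]phenol | COc1cc(OCc2ccccc2)c(Cc2c(OCc3ccccc3)cc(OCc3ccccc3)cc2OCc2ccccc2)c(O)c1C | intermediate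
26 | 2-[(2,6-dihydroxy-4-methoxy-3-methylphenyl)methyl]benzene-1,3,5-triol | COc1cc(O)c(Cc2c(O)cc(O)cc2O)c(O)c1C | intermediate
27 | butanoyl chloride | CCCC(Cl)=O | starting material
28 | 1-[3-[(3-butanoyl-2,6-dihydroxy-4-methoxy-5-methylphenyl)methyl]-2,4,6-trihydroxyphenyl]butan-1-one | CCCC(=O)c1c(O)cc(O)c(Cc2c(O)c(C)c(OC)c(C(=O)CCC)c2O)c1O | intermediate
29 | phloroglucinol (benzene-1,3,5-triol) | Oc1cc(O)cc(O)c1 | starting material
30 | 1-(2,4,6-trihydroxyphenyl)butan-1-one | CCCC(=O)c1c(O)cc(O)cc1O | intermediate
31 | 2-butanoyl-3,5-dihydroxy-6,6-dimethylcyclohexa-2,4-dien-1-one (butyrylfilicinic acid) | CCCC(=O)C1=C(O)C=C(O)C(C)(C)C1=O | intermediate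
32 | 2-butanoyl-4-[(dimethylamino)methyl]-3,5-dihydroxy-6,6-dimethylcyclohexa-2,4-dien-1-one hydroiodide | CCCC(=O)C1=C(O)C(C[NH+](C)C)=C(O)C(C)(C)C1=O.[I-] | intermediate (not isolated)
33 | 2-butanoyl-3-hydroxy-6,6-dimethyl-4-methylidenecyclohex-2-ene-1,5-dione | CCCC(=O)C1=C(O)C(=C)C(=O)C(C)(C)C1=O | intermediate (not isolated)
34 | Filixsaure as drawn (achiral) | CCCC(=O)C1=C(O)C(Cc2c(O)c(Cc3c(O)c(C)c(OC)c(C(=O)CCC)c3O)c(O)c(C(=O)CCC)c2O)=C(O)C(C)(C)C1=O | target

**Count**

Total: 12 steps. Longest linear sequence: 7 steps (steps 1, 2, 5, 7, 8, 9, 12).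

**Steps most likely to fail**

1. Step 7. The vinylogous-ester cyclobutenone may open only slowly, so the vinylketene is present at low concentration and could be lost by oligomerization or by acylating the product phenol before the moderately nucleophilic, volatile methyl ynol ether captures it; the sequence could also stall at the vinylcyclobutenone stage. The fallback sets out from 17 and comes back at 26, and changes the annulation partner to a silyl ynol ether, a stronger ketenophile, with the methyl ether introduced afterwards. Lithium prop-1-yn-1-olate F1 (from ethyl 2,2-dibromopropanoate and t-BuLi, THF, −78 → 0 °C) would be O-silylated with TIPSCl to triisopropyl(prop-1-yn-1-yloxy)silane F2. Heating 17 with F2 (toluene, 80–110 °C) should give, by the same annulation, 5-(benzyloxy)-2-methyl-3-(triisopropylsilyloxy)-6-[[2,4,6-tris(benzyloxy)phenyl]methyl]phenol F3, whose three ring C oxygens are again all different (OH, OSi, OBn). Benzylation of the free phenol (NaH, benzyl bromide, DMF, 0 °C) would give [3,5-bis(benzyloxy)-2-methyl-4-[[2,4,6-tris(benzyloxy)phenyl]methyl]phenoxy]triisopropylsilane F4. TBAF (THF, 0 °C) would then free 3,5-bis(benzyloxy)-2-methyl-4-[[2,4,6-tris(benzyloxy)phenyl]methyl]phenol F5, and O-methylation (MeI, K2CO3, acetone) would give 1,3-bis(benzyloxy)-5-methoxy-4-methyl-2-[[2,4,6-tris(benzyloxy)phenyl]methyl]benzene F6. Hydrogenolysis as in step 8 returns to 26.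

2. Step 5. Dimerization of the monoalkylketene, and loss of the heat- and acid-sensitive benzyl ethynyl ether by sigmatropic rearrangement or polymerization, may outrun the [2+2] cycloaddition. The fallback sets out from 7 (through 15 and 16 as in step 5) and comes back at 17, and avoids the benzyl ynol ether altogether. Commercial ethoxyacetylene, usable in large excess, would trap the ketene to give 3-ethoxy-4-[[2,4,6-tris(benzyloxy)phenyl]methyl]cyclobut-2-en-1-one F7. Acid-catalysed alkoxy exchange of this vinylogous ester (benzyl alcohol 8 in excess, cat. TsOH, benzene, ethanol distilled off) should then give 17. Migration of the substituent is not expected, because enolization towards C4 would require an antiaromatic cyclobutadienol.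

3. Step 9. Over-acylation of ring B, AlCl3-mediated cleavage of the methyl ether next to the new ketone, or acid-induced fragmentation and scrambling of the electron-rich diarylmethane link may erode the bis-ketone. The fallback sets out from 26 and comes back at 28, and replaces the acyl chloride/AlCl3 acylation by a nitrile-based Houben–Hoesch acylation. Butanenitrile, ZnCl2 and HCl gas in Et2O at 0 °C should give 1-[3-[(3-butanimidoyl-2,6-dihydroxy-4-methoxy-5-methylphenyl)methyl]-2,4,6-trihydroxyphenyl]butan-1-imine dihydrochloride F8; each ring is shut down after one C–C bond formation, no O-acylation occurs, and no ether-cleaving Lewis acid is present. Hydrolysis in water at 90 °C then gives 28.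

**Further compounds**

F1 | step 7 | lithium prop-1-yn-1-olate | CC#C[O-].[Li+]
F2 | step 7 | triisopropyl(prop-1-yn-1-yloxy)silane | CC#CO[Si](C(C)C)(C(C)C)C(C)C
F3 | step 7 | 5-(benzyloxy)-2-methyl-3-(triisopropylsilyloxy)-6-[[2,4,6-tris(benzyloxy)phenyl]methyl]phenol | Cc1c(O)c(Cc2c(OCc3ccccc3)cc(OCc3ccccc3)cc2OCc2ccccc2)c(OCc2ccccc2)cc1O[Si](C(C)C)(C(C)C)C(C)C
F4 | step 7 | [3,5-bis(benzyloxy)-2-methyl-4-[[2,4,6-tris(benzyloxy)phenyl]methyl]phenoxy]triisopropylsilane | Cc1c(OCc2ccccc2)c(Cc2c(OCc3ccccc3)cc(OCc3ccccc3)cc2OCc2ccccc2)c(OCc2ccccc2)cc1O[Si](C(C)C)(C(C)C)C(C)C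
F5 | step 7 | 3,5-bis(benzyloxy)-2-methyl-4-[[2,4,6-tris(benzyloxy)phenyl]methyl]phenol | Cc1c(OCc2ccccc2)c(Cc2c(OCc3ccccc3)cc(OCc3ccccc3)cc2OCc2ccccc2)c(OCc2ccccc2)cc1O
F6 | step 7 | 1,3-bis(benzyloxy)-5-methoxy-4-methyl-2-[[2,4,6-tris(benzyloxy)phenyl]methyl]benzene | COc1cc(OCc2ccccc2)c(Cc2c(OCc3ccccc3)cc(OCc3ccccc3)cc2OCc2ccccc2)c(OCc2ccccc2)c1C
F7 | step 5 | 3-ethoxy-4-[[2,4,6-tris(benzyloxy)phenyl]methyl]cyclobut-2-en-1-one (racemic) | CCOC1=CC(=O)C1Cc1c(OCc2ccccc2)cc(OCc2ccccc2)cc1OCc1ccccc1
F8 | step 9 | 1-[3-[(3-butanimidoyl-2,6-dihydroxy-4-methoxy-5-methylphenyl)methyl]-2,4,6-trihydroxyphenyl]butan-1-imine dihydrochloride | CCCC(=[NH2+])c1c(O)cc(O)c(Cc2c(O)c(C)c(OC)c(C(=[NH2+])CCC)c2O)c1O.[Cl-].[Cl-]
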